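## Retrosynthetic overview

- Candidone 7 ⇒ O-methylation of the 5-OH of (2S)-5-hydroxy-7-methoxy-8-prenylflavanone 6.
- 6 ⇒ para-Claisen (Claisen then Cope) rearrangement of the 5-O-prenyl ether 3; this makes the C8–CH2 bond.
- 3 ⇒ (2S)-pinostrobin 1 + prenyl alcohol 2 (Mitsunobu etherification).
- No ring is built: the benzene ring, the pyranone ring and the C2 stereocentre are all bought in 1 and carried through unchanged.

Assumption: natural (2S)-(−)-pinostrobin (5-hydroxy-7-methoxyflavanone) is bought as the single enantiomer and its ee is confirmed by chiral HPLC before use.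

## Route

Step 1
Reactants: 1 (2S)-pinostrobin; 2 3-methylbut-2-en-1-ol
Product: 3 (2S)-7-methoxy-5-[(3-methylbut-2-en-1-yl)oxy]flavanone
Conditions: PPh3, DIAD, THF, 0 °C → rt
Reagents that add atoms: none
Why: Mitsunobu etherification of the chelated but sufficiently acidic 5-OH under non-basic conditions, which avoids the base-induced retro-oxa-Michael ring opening that would racemise C2, so the purchased (S) centre is carried through untouched.

Step 2
Reactants: 3 (2S)-7-methoxy-5-[(3-methylbut-2-en-1-yl)oxy]flavanone
Product: 6 (2S)-5-hydroxy-7-methoxy-8-(3-methylbut-2-en-1-yl)flavanone, via ortho-dienone 4 (not isolated), via para-dienone 5 (not isolated)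
Conditions: Eu(fod)3 (10 mol%), CHCl3, 60 °C
Reagents that add atoms: none
Why: Eu(III)-catalysed para-Claisen rearrangement, in which the aromatic Claisen [3,3] shift goes to C6 (C4a is blocked) to give the congested 1,1-dimethylallyl dienone 4, the Cope [3,3] shift then moves the chain to C8 as the linear prenyl group in 5, and enolisation gives the chelated phenol; no bond at C2 is touched.

Step 3
Reactants: 6 (2S)-5-hydroxy-7-methoxy-8-(3-methylbut-2-en-1-yl)flavanone
Product: 7 candidone
Conditions: MeOH, PPh3, DIAD, THF, 0 °C → rt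
Reagents that add atoms: methanol CO
Why: Mitsunobu O-methylation of the chelated 5-OH, the same non-basic reaction type as step 1, so the flavanone ring is not opened, the prenyl alkene and ketone are inert, and C2 keeps its S configuration.

## Compound list

1 | (2S)-pinostrobin, (2S)-5-hydroxy-7-methoxy-2-phenylchroman-4-one | COc1cc(O)c2c(c1)O[C@H](c1ccccc1)CC2=O | starting material
2 | 3-methylbut-2-en-1-ol (prenyl alcohol) | CC(C)=CCO | starting material
3 | (2S)-7-methoxy-5-[(3-methylbut-2-en-1-yl)oxy]-2-phenylchroman-4-one | COc1cc(OCC=C(C)C)c2c(c1)O[C@H](c1ccccc1)CC2=O | intermediate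
4 | ortho-dienone: (2S)-7-methoxy-6-(2-methylbut-3-en-2-yl)-2-phenyl-2,3-dihydro-4H-chromene-4,5(6H)-dione, C6 epimers | C=CC(C)(C)C1C(=O)C2=C(C=C1OC)O[C@H](c1ccccc1)CC2=O | intermediate
5 | para-dienone: (2S)-7-methoxy-8-(3-methylbut-2-en-1-yl)-2-phenyl-2,3-dihydro-4H-chromene-4,5(8H)-dione, C8 epimers | COC1=CC(=O)C2=C(C1CC=C(C)C)O[C@H](c1ccccc1)CC2=O | intermediate
6 | (2S)-5-hydroxy-7-methoxy-8-(3-methylbut-2-en-1-yl)-2-phenylchroman-4-one | COc1cc(O)c2c(c1CC=C(C)C)O[C@H](c1ccccc1)CC2=O | intermediate
7 | candidone, (2S)-5,7-dimethoxy-8-(3-methylbut-2-en-1-yl)-2-phenylchroman-4-one | COc1cc(OC)c2c(c1CC=C(C)C)O[C@H](c1ccccc1)CC2=O | target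

## Summary

Total step count: 3. Longest linear sequence: 3 steps (1 → 3 → 6 → 7).

The route has only three steps, so all three are ranked here, most risky first.

**Step 2 (para-Claisen).** Dienone 4 can enolise before the Cope shift and give the 6-(1,1-dimethylallyl) isomer, or the ether can lose the prenyl group and return 1. The fallback replaces the rearrangement by a cross-coupling. It sets out from 1, which is O-methylated under the conditions of step 3 (MeOH, PPh3, DIAD, THF) to (2S)-5,7-dimethoxyflavanone F1. Iodination with NIS (cat. TFA, MeCN, 0 °C) is expected to go to C8 once the 5-oxygen is alkylated, giving (2S)-8-iodo-5,7-dimethoxyflavanone F2; any 6-iodo isomer is removed by chromatography. A base-free Stille coupling with tributyl(3-methylbut-2-en-1-yl)stannane (Pd(PPh3)4, DMF, 90 °C) then comes back to the route at 7.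

**Step 3 (methylation of the chelated 5-OH).** The hydrogen-bonded phenol may react slowly, and forcing it with base would open the ring to the chalcone and erode the ee. The fallback masks the carbonyl by a redox detour. It sets out from 6, which is reduced (NaBH4, THF/MeOH, 0 °C) to (2S)-5-hydroxy-7-methoxy-8-prenylflavan-4-ol F3 (C4 epimers, used together). In F3 the phenol is no longer chelated and C2 cannot epimerise by ring opening. Ordinary phenol methylation (MeI, K2CO3, acetone, rt) gives (2S)-5,7-dimethoxy-8-prenylflavan-4-ol F4. Oxidation of the benzylic alcohol (Dess–Martin periodinane, NaHCO3, CH2Cl2) comes back to the route at 7.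

**Step 1 (Mitsunobu prenylation).** The prenyl oxyphosphonium ion can partly ionise (SN2′ ether, C-alkylation, isoprene), or the chelated phenol may couple slowly. The fallback builds the prenyl ether in two stages without a Mitsunobu reaction. It sets out from 1, which undergoes Tsuji–Trost O-allylation with allyl methyl carbonate (Pd(PPh3)4 cat., THF, rt) to give (2S)-5-allyloxy-7-methoxyflavanone F5. Olefin cross-metathesis with 2-methyl-2-butene (Grubbs II 5 mol%, CH2Cl2, 40 °C) turns the allyl into the prenyl ether and comes back to the route at 3.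

## Further compounds

F1 | step 2 | (2S)-5,7-dimethoxy-2-phenylchroman-4-one | COc1cc(OC)c2c(c1)O[C@H](c1ccccc1)CC2=O
F2 | step 2 | (2S)-8-iodo-5,7-dimethoxy-2-phenylchroman-4-one | COc1cc(OC)c2c(c1I)O[C@H](c1ccccc1)CC2=O
F3 | step 3 | (2S)-5-hydroxy-7-methoxy-8-(3-methylbut-2-en-1-yl)-2-phenylchroman-4-ol, C4 epimers | COc1cc(O)c2c(c1CC=C(C)C)O[C@H](c1ccccc1)CC2O
F4 | step 3 | (2S)-5,7-dimethoxy-8-(3-methylbut-2-en-1-yl)-2-phenylchroman-4-ol, C4 epimers | COc1cc(OC)c2c(c1CC=C(C)C)O[C@H](c1ccccc1)CC2O
F5 | step 1 | (2S)-5-(allyloxy)-7-methoxy-2-phenylchroman-4-one | COc1cc(OCC=C)c2c(c1)O[C@H](c1ccccc1)CC2=O
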